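Which flask, dawn, spring or dusk, holds the most ring? I answered with two amounts: the charge c and a ring ceiling C.

| flask | starting material | temperature | remark | time |
|---|---|---|---|---|
| west | 0.55 M | 35 °C | run made earlier |  |
| north-east | 0.83 M | 68 °C | run made earlier |  |
| dawn | 1.1 M | 20 °C |  | 3.0 min |
| spring | 1.1 M | 80 °C |  | 3.0 min |
| dusk | 1.1 M | 50 °C |  | 3.0 min |

| run | time / s | ring / % | starting material / % |
|---|---|---|---|
| west | 10.0 | 3.2 | 75.6 |
| west | 20.0 | 6.3 | 70.9 |
| west | 40.0 | 11.1 | 65.9 |
| west | 80.0 | 19.3 | 58.2 |
| north-east | 10.0 | 36.0 | 35.7 |
| north-east | 15.0 | 43.7 | 24.5 |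

(scatter of a reading: 0.3 percentage points)

* the flask that comes out highest in amount of ring, in percent of the starting material charged, or "all alike" when all lie within 1.5 percentage points (dawn / spring / dusk / all alike)
* ring at the end, in percent of the starting material charged, dawn
* ring at the end, in percent of the starting material charged, spring
* ring at the end, in percent of the starting material charged, dusk

- a reading or a percentage of ring counts all its forms, free or not
- a reading of starting material is of its free form alone

My own supposition was that ring forms first order from free starting material and is lost on meeting starting material, one of each. The west run's missing material at 20.0 s I took as pairs of starting material in equilibrium, which reads K = 0.412 M⁻¹. What was missing beyond those pairs at each run's last reading, with that K held for both temperatures, counted double, giving ring lost L = 0.0196 M in west and 0.115 M in north-east.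

With P the ring concentration at that last reading, replacing the ring curve by its mean, P/2, gave C = (P+L)/L × P/2: 0.340 M in west, 0.754 M in north-east. This C is the ring concentration at which making and loss balance, a selectivity factor with the unit of concentration.

Ring per second from west's last reading and north-east's first, with its logarithm straight in temperature, comes over 3.0 min to 148 % of the charge for dusk and 12.7 % for dawn, so I took dusk and spring as finished and kept dawn out of this reckoning. With the charge finished, the same mean gives 2C(c−P) = P(c+P). Taking ln C as straight in temperature, I got C = 0.488 M and ring 39.0 % for dusk, and C = 1.01 M and ring 54.3 % for spring. So I put spring ahead of dusk, and dawn, at its 12.7 %, behind both.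

The forecast said dusk, with 13 %, 47 % and 71 % for dawn, spring and dusk, reasoning that “This side path is invisible at 35 °C”.

The simulation gave spring: 8.25 % in dawn, 53.6 % in spring, 42.2 % in dusk.

    starting material + ring → side product (k = 0.0193 M⁻¹ s⁻¹, Ea = 74.0 kJ mol⁻¹)
    2 starting material ⇌ open dimer (K = 0.440 M⁻¹, k = 0.170 M⁻¹ s⁻¹, Ea = 70.0 kJ mol⁻¹, ΔH = 6.00 kJ mol⁻¹)
    ring ⇌ isomer of the product (K = 0.320, k = 0.00441 s⁻¹, Ea = 84.0 kJ mol⁻¹, ΔH = −41.0 kJ mol⁻¹)
    starting material → ring (k = 0.0175 s⁻¹, Ea = 83.0 kJ mol⁻¹)
    starting material + ring ⇌ idle adduct, settled at all times (K = 0.420 M⁻¹, ΔH = −27.0 kJ mol⁻¹)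
    (constants at 50 °C)

With starting material + ring → side product struck out, spring holds 92.0 % of ring. For the neighbour of dusk run at 75 °C, the ceiling comes to 0.892 M and the reckoned ring to 51.7 %, and that flask holds 52.0 %.

The readings are calculated with made-up constants; scatter was added.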